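(The constants stand for no real mixture; the run is a simulation.)

The ratio that matters here is target made per isomer made, and it comes from following one molecule of substrate through its forks.

in all of them: substrate 0.20 M; coupling partner 0.400 M; time 8.0 min

|  | temperature | remark |
|---|---|---|
| epsilon | 20 °C |  |
| delta |  | at 20 °C until 6.0 min, from then on at 50 °C |
| gamma | 35 °C |  |
| alpha | 50 °C |  |

1. the flask with the highest amount of target, in percent of the substrate charged ("all alike" if they lie within 1.5 percentage points) (epsilon / delta / gamma / alpha / all alike)
2. final target, as a percentage of the substrate charged, in epsilon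
3. final target, as a percentage of the substrate charged, in delta
4. final target, as a percentage of the substrate charged, in gamma
5. final target, as a percentage of the substrate charged, in alpha

- percentages count the substrate that a species holds: one side product counts as two
- at 50 °C the constants are as listed, elsewhere as the activation energies and enthalpies make them

    substrate + tautomer → side product (k1 = 0.0825 M⁻¹ s⁻¹, Ea1 = 74.0 kJ mol⁻¹)
    coupling partner ⇌ dormant form (K2 = 1.0, k2 = 0.00735 s⁻¹, Ea2 = 87.0 kJ mol⁻¹, ΔH2 = 8.00 kJ mol⁻¹)
    substrate + coupling partner ⇌ isomer of the product (K3 = 40 M⁻¹, k3 = 0.0325 M⁻¹ s⁻¹, Ea3 = 68.0 kJ mol⁻¹, ΔH3 = −36.0 kJ mol⁻¹)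
    coupling partner + tautomer → target (k4 = 0.0960 M⁻¹ s⁻¹, Ea4 = 66.0 kJ mol⁻¹)
    substrate ⇌ tautomer (K5 = 1.8, k5 = 0.0854 s⁻¹, Ea5 = 81.0 kJ mol⁻¹, ΔH5 = 21.0 kJ mol⁻¹)
    (constants at 50 °C)

In alpha, at 50 °C, a substrate molecule either becomes tautomer at 0.0854 s⁻¹ or joins the coupling partner as isomer at 0.0130 s⁻¹, with [coupling partner] taken at its charge. A tautomer molecule then returns at 0.0474 s⁻¹, goes on to target at 0.0384 s⁻¹, or meets substrate to give side product. With [substrate] at a rough opening 0.100 M, that exit runs at 0.00825 s⁻¹. Target per isomer is the forward rate times the tautomer's share going to target, over the isomer exit: 2.68. Side product, counted as 2, stands to target as 0.430, so the chance of ending as target is 0.555.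

The weak link is [substrate], which sinks through the run. A mean of 0.0500 M brings the side exit to 0.00413 s⁻¹ and gives the target's chance 0.636, the share of consumed substrate that ends as target, with the isomer counted as an end although its step runs back. The same forks give the time constant of the substrate and tautomer pool, 0.609 min, far shorter than 8.0 min. My figure for alpha is therefore 63.6 %.

In epsilon, at 20 °C, the equilibrium constant of tautomer formation becomes 0.809. The rates become 0.00390 s⁻¹ forward, 0.00483 s⁻¹ back, 0.00311 s⁻¹ to target, 9.75 × 10⁻⁴ s⁻¹ to isomer and 2.46 × 10⁻⁴ s⁻¹ to side product. The chance is then 0.551, and the time constant 9.56 min exceeds the time allowed. As an estimate, that puts epsilon below 31.2 %. Counting gamma midway between the two chances, and delta as cold until 6.0 min and hot afterwards, my reckoning picks alpha.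

The forecast also names alpha, holding that “the hottest flask wins”. It gives 24 % for epsilon, 52 % for delta, 57 % for gamma and 73 % for alpha, so for alpha it stands above my figure.

The simulation gives alpha, with 24.4 % in epsilon, 51.7 % in delta, 51.4 % in gamma and 65.8 % in alpha.

At 8.00 min alpha still holds 0.783 % substrate and 1.18 % tautomer, so the target's chance 0.636 gives 62.4 % target. Part of what holds alpha down is the tautomer's return, together with the time allowed: without that step target reaches 81.4 %, and a tenfold time gives 81.9 %. Epsilon left until 15 min has the same charges and temperature, and holds 16.1 % substrate and 11.2 % tautomer. Its chance 0.551 therefore gives 40.0 % target, and the computed flask holds 35.9 %.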